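Start from the slowness of the first exchange: in Saturday's run the complex with one exchanged took 6.00 h to pass half of its last reading, and the new flasks stand 2.5 d, ten times as long. Compare these two times, and reckon from the plateau, not from the rise.

| flask | starting complex | incoming ligand | remark | time |
|---|---|---|---|---|
| Friday's | 0.39 M | 0.49 equiv | run made earlier |  |
| Saturday's | 0.39 M | 0.95 equiv | run made earlier |  |
| Monday's | 0.39 M | 1.6 equiv | run made earlier |  |
| summer | 0.39 M | 0.500 equiv |  | 2.5 d |
| midnight | 0.39 M | 1.20 equiv |  | 2.5 d |
| noon | 0.39 M | 1.50 equiv |  | 2.5 d |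

| run | time / h | complex with one exchanged / % | complex with three exchanged / % |
|---|---|---|---|
| Friday's | 3.00 | 7.2 | 0.3 |
| Friday's | 6.00 | 11.2 | 0 |
| Friday's | 12.0 | 16.9 | 0.4 |
| Friday's | 20.0 | 21.2 | 0.8 |
| Friday's | 40.0 | 25.6 | 1.0 |
| Saturday's | 3.00 | 12.5 | 0 |
| Saturday's | 6.00 | 19.4 | 0.2 |
| Saturday's | 12.0 | 26.0 | 0.2 |
| Saturday's | 20.0 | 33.1 | 0 |
| Saturday's | 40.0 | 36.6 | 0.4 |
| Monday's | 8.00 | 28.1 | 0.5 |
| Monday's | 15.0 | 37.7 | 0.6 |
| Monday's | 25.0 | 42.7 | 0.7 |
| Monday's | 30.0 | 42.3 | 2.1 |
| Monday's | 40.0 | 42.1 | 2.6 |

(readings scatter by 0.5 percentage points)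

- the numbers in the tables scatter with a standard deviation of 0.5 percentage points

- complex with one exchanged at the end, in percent of the starting complex charged, for each flask in turn (summer, midnight, noon)

Freeze the plateau into one number. Treat each last reading as if the first exchange stood alone, then divide the square of the complex with one exchanged by the product of the starting complex and incoming ligand remaining. Friday gives 0.376 and Saturday 0.362; their mean, 0.369, is the plateau quotient, an apparent equilibrium constant. Monday's reading gives a lower 0.260, so above Saturday's charge draw a straight line to Monday's value. That line gives 0.323 for midnight and 0.275 for noon.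

Solving the quotient for the amount gives 25.8% in summer, 39.6% at midnight and 41.7% at noon.

The forecast gave 27.5%, 40% and 41.5%, holding that “all the flasks should be near their plateaus”. The flasks give 25.5%, 37.9% and 39.8%.

    complex with one exchanged → side product (k = 0.00410 h⁻¹)
    complex with two exchanged + incoming ligand ⇌ leaving ligand + complex with three exchanged (K = 12.0, k = 0.0130 L mol⁻¹ h⁻¹)
    complex with one exchanged + incoming ligand ⇌ leaving ligand + complex with two exchanged (K = 0.300, k = 0.310 L mol⁻¹ h⁻¹)
    starting complex + incoming ligand ⇌ leaving ligand + complex with one exchanged (K = 1.20, k = 0.150 L mol⁻¹ h⁻¹)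

Reckoned from these results, the plateau quotient is 0.356 in summer and 0.282 at midnight. In summer the second exchange relaxes, both ways together, with a half-life of 0.140 d at the end, shorter than the 2.5 d the flask stands. At the end, summer holds 2.83% of complex with two exchanged and midnight 8.64%.

The earlier runs and the new flask are calculated with made-up constants, noise included.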